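**Plan** (carotenoid numbering: ring C1 = CMe2, C2 = CH2, C3 and C4 = carbinols, C5 = methyl-bearing, C6 = chain-bearing)

- Retrosynthesis: cut C7=C8 (Wittig, ring C10 aldehyde + C30 ylide), then C7'=C8' (Wittig, C20 dialdehyde + geranyl ylide); then cut the ring at C6–C1 and C5–C4 together (Michael/aldol annulation of ethyl acetoacetate with mesityl oxide).
- Enabling feature: in ring C1–C6 the C3 oxygen lies β to the quaternary C1 and α to C4, and C5=C6 carries a methyl and a carbon (C7) that can be a carboxyl. C1–C4 is therefore a mesityl oxide unit (C1 = enone β-carbon, C4 = its methyl) and Me–C5–C6–C7 an acetoacetate unit.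
- Forward: the ring is made first (C3=O, C4=C5, acidic C6–H). Ketone reduction, epoxidation of C4=C5 and base-induced epoxide opening then move the alkene to C5=C6 and leave the C4 hydroxyl.
- Chain: geranyl C10 + C20 dialdehyde give a C30 phosphonium salt; a final Wittig with the ring aldehyde and desilylation finish the route.
- Stereochemistry: C3 (R) from catalyst-controlled ketone reduction; C4 (S) relayed from C3 by hydroxyl-directed epoxidation (cis-diol); E-alkenes from Wittig reactions followed by thermal Z-to-E equilibration.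

Key step: step 1

Assumption: crocetin dialdehyde (the C20 dialdehyde) is taken as a purchasable polyene building block; the enone ester and its two successors are carried as epimer mixtures at the ester-bearing carbon, which is flattened when the alkene moves to C5=C6.

**Step 1**
Reactants: 1 mesityl oxide (4-methylpent-3-en-2-one); 2 ethyl acetoacetate
Product: 5 ethyl 2,6,6-trimethyl-4-oxocyclohex-2-ene-1-carboxylate (racemic), via Michael adduct 3 (not isolated), via aldol adduct 4 (not isolated)
Conditions: ZnCl2 (anhydrous, 0.2 equiv), heptane–toluene, reflux, Dean–Stark trap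
Reagents that add atoms: none
Why: The zinc-chelated enol of 2 adds to the β-carbon of Lewis-acid-activated 1 (Michael addition), which forges the C6–C1 bond at the quaternary carbon and gives 1,5-diketone 3; the mesityl-oxide-derived methyl ketone then enolises toward its CH3 and attacks the acetoacetate ketone (aldol, C4–C5 bond, 4), and loss of water gives enone 5. The closest known reaction type is the Robinson annulation of a β-keto ester with an enone under Lewis acid and azeotropic water removal. The ring closes by a 6-(enolendo)-exo-trig aldol, a favoured mode. No stereocentre of the target is set here; the only one formed, the ester-bearing carbon, is carried as a racemate and is flattened in step 4. The step needs regioselectivity in the aldol, which should be secured because the acetoacetate ketone is the more electrophilic carbonyl (β to the ester) and its own α-carbon is a hindered tertiary CH after the Michael step, whereas the alternative closure would need attack on the neopentyl-flanked ketone.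

**Step 2**
Reactants: 5 ethyl 2,6,6-trimethyl-4-oxocyclohex-2-ene-1-carboxylate
Product: 6 ethyl (4R)-4-hydroxy-2,6,6-trimethylcyclohex-2-ene-1-carboxylate (both C-1 epimers)
Conditions: (S)-2-methyl-CBS-oxazaborolidine (0.1 equiv), BH3·SMe2 (0.7 equiv), THF, −20 °C; MeOH quench
Reagents that add atoms: none
Why: Corey–Bakshi–Shibata reduction, in which the oxazaborolidine should bind the ketone with the alkenyl arm as the large group and deliver hydride 1,2 to one face to give the (4R)-carbinol (the future C3 centre), leaving the ester untouched; if the CH2–CMe2 arm proves the larger group, the antipodal catalyst is used.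

**Step 3**
Reactants: 6 ethyl (4R)-4-hydroxy-2,6,6-trimethylcyclohex-2-ene-1-carboxylate
Product: 7 ethyl (1S,5R,6R)-5-hydroxy-1,3,3-trimethyl-7-oxabicyclo[4.1.0]heptane-2-carboxylate (epoxide oxygen cis to the hydroxyl; both C-2 epimers)
Conditions: VO(acac)2 (0.02 equiv), t-BuOOH (1.5 equiv, in decane), toluene, 0 °C → rt
Reagents that add atoms: tert-butyl hydroperoxide, CC(C)(C)OO
Why: Vanadium-catalysed hydroxyl-directed epoxidation of a cyclic allylic alcohol, in which the vanadate ester of the C3 hydroxyl should deliver oxygen to the alkene face cis to it, so the future C4–O bond is set syn to C3–OH.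

**Step 4**
Reactants: 7 ethyl (1S,5R,6R)-5-hydroxy-1,3,3-trimethyl-7-oxabicyclo[4.1.0]heptane-2-carboxylate
Product: 8 ethyl (3S,4R)-3,4-dihydroxy-2,6,6-trimethylcyclohex-1-ene-1-carboxylate (cis-diol)
Conditions: NaOEt (0.3 equiv), EtOH, 0 → 40 °C; aq. NH4Cl work-up
Reagents that add atoms: none
Why: Base-induced E1cB opening of a β,γ-epoxy ester: the ester enolate should open the adjacent epoxide C–O bond to give the tetrasubstituted conjugated C5=C6 alkene and the C4 alkoxide with its configuration untouched (cis-diol); both ester epimers converge through the common enolate, and the syn hydroxyl cannot undergo Payne rearrangement.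

**Step 5**
Reactants: 8 ethyl (3S,4R)-3,4-dihydroxy-2,6,6-trimethylcyclohex-1-ene-1-carboxylate
Product: 9 ethyl (3S,4R)-3,4-bis(tert-butyldimethylsilyloxy)-2,6,6-trimethylcyclohex-1-ene-1-carboxylate
Conditions: TBSOTf (2.6 equiv), 2,6-lutidine (4 equiv), CH2Cl2, −40 → 0 °C
Reagents that add atoms: tert-butyldimethylsilyl trifluoromethanesulfonate, CC(C)(C)[Si](C)(C)OS(=O)(=O)C(F)(F)F
Why: Silyl triflate silylation, which should protect both hindered secondary hydroxyls as fluoride-labile ethers so that the final deprotection needs no acid near the allylic C4–O bond.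

**Step 6**
Reactants: 9 ethyl (3S,4R)-3,4-bis(tert-butyldimethylsilyloxy)-2,6,6-trimethylcyclohex-1-ene-1-carboxylate
Product: 10 [(3S,4R)-3,4-bis(tert-butyldimethylsilyloxy)-2,6,6-trimethylcyclohex-1-en-1-yl]methanol
Conditions: i-Bu2AlH (2.5 equiv), CH2Cl2, −78 → −20 °C; aq. KNaC4H4O6 (potassium sodium tartrate) work-up
Reagents that add atoms: none
Why: Hydride reduction of a conjugated ester to the allylic alcohol, which should proceed 1,2 and leave the silyl ethers intact.

**Step 7**
Reactants: 10 [(3S,4R)-3,4-bis(tert-butyldimethylsilyloxy)-2,6,6-trimethylcyclohex-1-en-1-yl]methanol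
Product: 11 (3S,4R)-3,4-bis(tert-butyldimethylsilyloxy)-2,6,6-trimethylcyclohex-1-ene-1-carbaldehyde
Conditions: MnO2 (activated, 15 equiv), CH2Cl2, rt
Reagents that add atoms: none
Why: Allylic alcohol oxidation on MnO2, which should stop cleanly at the conjugated aldehyde (C7) under neutral conditions.

**Step 8**
Reactants: 12 geranyl bromide ((2E)-1-bromo-3,7-dimethylocta-2,6-diene); 13 triphenylphosphine
Product: 14 [(2E)-3,7-dimethylocta-2,6-dien-1-yl]triphenylphosphonium bromide
Conditions: toluene, rt → 40 °C; salt filtered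
Reagents that add atoms: none
Why: SN2 quaternisation of a primary allylic bromide, which should give the phosphonium salt with the E-alkene unchanged.

**Step 9**
Reactants: 14 [(2E)-3,7-dimethylocta-2,6-dien-1-yl]triphenylphosphonium bromide; 15 crocetin dialdehyde ((2E,4E,6E,8E,10E,12E,14E)-2,6,11,15-tetramethylhexadeca-2,4,6,8,10,12,14-heptaenedial)
Product: 18 all-E 8'-apo-ψ-caroten-8'-al ((2E,4E,6E,8E,10E,12E,14E,16E,18E)-2,6,11,15,19,23-hexamethyltetracosa-2,4,6,8,10,12,14,16,18,22-decaenal), via geranylidene ylide 16 (not isolated), via 16Z aldehyde 17 (not isolated)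
Conditions: n-BuLi (1.0 equiv), THF, −78 °C; ylide added to 15 (3 equiv), THF, −78 → 0 °C; then heptane, reflux, dark
Reagents that add atoms: none
Why: Wittig olefination at one aldehyde of the symmetrical dialdehyde, favoured by inverse addition and excess dialdehyde; the new C7'=C8' bond should form as an E/Z mixture that thermal equilibration drives to the all-E isomer.

**Step 10**
Reactants: 18 all-E 8'-apo-ψ-caroten-8'-al
Product: 19 all-E 8'-apo-ψ-caroten-8'-ol ((2E,4E,6E,8E,10E,12E,14E,16E,18E)-2,6,11,15,19,23-hexamethyltetracosa-2,4,6,8,10,12,14,16,18,22-decaen-1-ol)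
Conditions: NaBH4 (1.0 equiv), THF–EtOH, 0 °C, dark
Reagents that add atoms: none
Why: Borohydride 1,2-reduction of a polyenal, which should give the primary allylic alcohol without touching the polyene.

**Step 11**
Reactants: 19 all-E 8'-apo-ψ-caroten-8'-ol
Product: 20 all-E (8'-apo-ψ-caroten-8'-yl)triphenylphosphonium bromide
Conditions: PPh3·HBr (1.05 equiv), CH2Cl2–MeOH, 0 °C → rt, dark
Reagents that add atoms: triphenylphosphine hydrobromide, [PH+](c1ccccc1)(c1ccccc1)c1ccccc1.[Br-]
Why: Acid-mediated ionisation of the polyenyl allylic alcohol and capture of the delocalised cation by PPh3 at the unhindered terminus, the standard way to carotenoid Wittig salts.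

**Step 12**
Reactants: 20 all-E (8'-apo-ψ-caroten-8'-yl)triphenylphosphonium bromide; 11 (3S,4R)-3,4-bis(tert-butyldimethylsilyloxy)-2,6,6-trimethylcyclohex-1-ene-1-carbaldehyde
Product: 23 all-E (3R,4S)-3,4-bis(tert-butyldimethylsilyloxy)-β,ψ-carotene, via C30 ylide 21 (not isolated), via 7Z isomer 22 (not isolated)
Conditions: NaN(SiMe3)2 (1.0 equiv), THF, −78 °C; then 11, −78 °C → rt; then heptane, 80 °C, dark, argon; crystallisation
Reagents that add atoms: none
Why: Wittig olefination of the cyclocitral-type aldehyde with a semi-stabilised polyenyl ylide, which should form C7=C8; the crowded 7Z isomer should revert to 7E on heating, and no carbanion is placed next to the allylic C4–O bond.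

**Step 13**
Reactants: 23 all-E (3R,4S)-3,4-bis(tert-butyldimethylsilyloxy)-β,ψ-carotene
Product: 24 (3R,4S)-β,ψ-carotene-3,4-diol (all-E; CNP0310445.2)
Conditions: Bu4NF (3 equiv), THF, 0 °C → rt, dark, argon
Reagents that add atoms: none
Why: Fluoride-induced desilylation, which should free both hydroxyls under non-acidic conditions that spare the polyene and the ionisable allylic C4–OH.

**Compound list**
1 | mesityl oxide (4-methylpent-3-en-2-one) | CC(C)=CC(C)=O | starting material
2 | ethyl acetoacetate | CCOC(=O)CC(C)=O | starting material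
3 | ethyl 2-acetyl-3,3-dimethyl-5-oxohexanoate (racemic Michael adduct) | CCOC(=O)C(C(C)=O)C(C)(C)CC(C)=O | intermediate
4 | ethyl 2-hydroxy-2,6,6-trimethyl-4-oxocyclohexane-1-carboxylate (aldol adduct, diastereomer mixture) | CCOC(=O)C1C(C)(O)CC(=O)CC1(C)C | intermediate
5 | ethyl 2,6,6-trimethyl-4-oxocyclohex-2-ene-1-carboxylate (racemic) | CCOC(=O)C1C(C)=CC(=O)CC1(C)C | intermediate
6 | ethyl (4R)-4-hydroxy-2,6,6-trimethylcyclohex-2-ene-1-carboxylate (both C-1 epimers) | CCOC(=O)C1C(C)=C[C@H](O)CC1(C)C | intermediate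
7 | ethyl (1S,5R,6R)-5-hydroxy-1,3,3-trimethyl-7-oxabicyclo[4.1.0]heptane-2-carboxylate (both C-2 epimers) | CCOC(=O)C1[C@]2(C)O[C@@H]2[C@H](O)CC1(C)C | intermediate
8 | ethyl (3S,4R)-3,4-dihydroxy-2,6,6-trimethylcyclohex-1-ene-1-carboxylate | CCOC(=O)C1=C(C)[C@H](O)[C@H](O)CC1(C)C | intermediate
9 | ethyl (3S,4R)-3,4-bis(tert-butyldimethylsilyloxy)-2,6,6-trimethylcyclohex-1-ene-1-carboxylate | CCOC(=O)C1=C(C)[C@H](O[Si](C)(C)C(C)(C)C)[C@H](O[Si](C)(C)C(C)(C)C)CC1(C)C | intermediate
10 | [(3S,4R)-3,4-bis(tert-butyldimethylsilyloxy)-2,6,6-trimethylcyclohex-1-en-1-yl]methanol | OCC1=C(C)[C@H](O[Si](C)(C)C(C)(C)C)[C@H](O[Si](C)(C)C(C)(C)C)CC1(C)C | intermediate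
11 | (3S,4R)-3,4-bis(tert-butyldimethylsilyloxy)-2,6,6-trimethylcyclohex-1-ene-1-carbaldehyde | O=CC1=C(C)[C@H](O[Si](C)(C)C(C)(C)C)[C@H](O[Si](C)(C)C(C)(C)C)CC1(C)C | intermediate
12 | geranyl bromide | CC(C)=CCC/C(C)=C/CBr | starting material
13 | triphenylphosphine | c1ccc(cc1)P(c1ccccc1)c1ccccc1 | starting material
14 | [(2E)-3,7-dimethylocta-2,6-dien-1-yl]triphenylphosphonium bromide | CC(C)=CCC/C(C)=C/C[P+](c1ccccc1)(c1ccccc1)c1ccccc1.[Br-] | intermediate
15 | crocetin dialdehyde (all-E) | O=C/C(C)=C/C=C/C(C)=C/C=C/C=C(C)/C=C/C=C(C)/C=O | starting material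
16 | geranylidenetriphenylphosphorane | CC(C)=CCC/C(C)=C/C=P(c1ccccc1)(c1ccccc1)c1ccccc1 | intermediate
17 | 16Z isomer of 8'-apo-ψ-caroten-8'-al | CC(C)=CCC\C(C)=C\C=C/C(C)=C/C=C/C(C)=C/C=C/C=C(C)/C=C/C=C(C)/C=O | intermediate
18 | all-E 8'-apo-ψ-caroten-8'-al | CC(C)=CCC/C(C)=C/C=C/C(C)=C/C=C/C(C)=C/C=C/C=C(C)/C=C/C=C(C)/C=O | intermediate
19 | all-E 8'-apo-ψ-caroten-8'-ol | CC(C)=CCC/C(C)=C/C=C/C(C)=C/C=C/C(C)=C/C=C/C=C(C)/C=C/C=C(C)/CO | intermediate
20 | all-E (8'-apo-ψ-caroten-8'-yl)triphenylphosphonium bromide | CC(C)=CCC/C(C)=C/C=C/C(C)=C/C=C/C(C)=C/C=C/C=C(C)/C=C/C=C(C)/C[P+](c1ccccc1)(c1ccccc1)c1ccccc1.[Br-] | intermediate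
21 | all-E (8'-apo-ψ-caroten-8'-ylidene)triphenylphosphorane | CC(C)=CCC/C(C)=C/C=C/C(C)=C/C=C/C(C)=C/C=C/C=C(C)/C=C/C=C(C)/C=P(c1ccccc1)(c1ccccc1)c1ccccc1 | intermediate
22 | 7Z isomer of (3R,4S)-3,4-bis(tert-butyldimethylsilyloxy)-β,ψ-carotene | CC(C)=CCC/C(C)=C/C=C/C(C)=C/C=C/C(C)=C/C=C/C=C(C)/C=C/C=C(C)/C=C\C1=C(C)[C@H](O[Si](C)(C)C(C)(C)C)[C@H](O[Si](C)(C)C(C)(C)C)CC1(C)C | intermediate
23 | all-E (3R,4S)-3,4-bis(tert-butyldimethylsilyloxy)-β,ψ-carotene | CC(C)=CCC/C(C)=C/C=C/C(C)=C/C=C/C(C)=C/C=C/C=C(C)/C=C/C=C(C)/C=C/C1=C(C)[C@H](O[Si](C)(C)C(C)(C)C)[C@H](O[Si](C)(C)C(C)(C)C)CC1(C)C | intermediate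
24 | (3R,4S)-β,ψ-carotene-3,4-diol (all-E) | CC(C)=CCC/C(C)=C/C=C/C(C)=C/C=C/C(C)=C/C=C/C=C(C)/C=C/C=C(C)/C=C/C1=C(C)[C@H](O)[C@H](O)CC1(C)C | target

**Totals**
Total step count: 13. Longest linear sequence: 9 steps (steps 1–7, 12, 13); the chain branch is steps 8–11.

**Steps most likely to fail**

Step 12. The polyenyl ylide may add only slowly to the aldehyde, which is flanked by the gem-dimethyl carbon and the methyl-bearing alkene carbon; γ-deprotonation of the aldehyde followed by loss of silanolate, and decay of the ylide, may then compete. Fallback, setting out from 10 and 18 and returning at 23: the roles of the partners are exchanged. Appel reaction of 10 (CBr4, PPh3, CH2Cl2, 0 °C) should give [(3S,4R)-3,4-bis(tert-butyldimethylsilyloxy)-2,6,6-trimethylcyclohex-1-en-1-yl]methyl bromide F7. PPh3 in toluene should convert it into the triphenylphosphonium bromide F8. NaOMe in CH2Cl2–MeOH should generate its ylide F9, which is condensed with the unhindered aldehyde 18; the same thermal equilibration then leads to 23. Steps 7, 10 and 11 fall away.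

Step 2. Facial selectivity may be poor because the nominally small arm (CH2 next to a quaternary carbon) is not much smaller than the alkenyl arm, and the racemic ester centre may give a mismatched epimer. Fallback, setting out from 5 and returning at 6: resolution instead of asymmetric reduction. Luche reduction (NaBH4, CeCl3·7H2O, MeOH, 0 °C) should give racemic ethyl 4-hydroxy-2,6,6-trimethylcyclohex-2-ene-1-carboxylate F1. Lipase PS (Burkholderia cepacia) with vinyl acetate in t-BuOMe should acetylate one enantiomer. By the usual empirical model for lipases this is the (4S)-alcohol, whose larger arm is the CH2–CMe2 side, giving ethyl (4S)-4-acetoxy-2,6,6-trimethylcyclohex-2-ene-1-carboxylate F2, which is separated; the unreacted (4R)-alcohol is 6.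

Step 4. Removal of the ester α-proton, which sits between two fully substituted carbons, may be slow, so that ethoxide attack on the epoxide or lactonisation of the hydroxy ester competes. Fallback, setting out from 7 and returning at 11: the elimination is moved to the aldehyde oxidation level, where the α-proton is far more acidic. TBSCl/imidazole in DMF should give ethyl (1S,5R,6R)-5-(tert-butyldimethylsilyloxy)-1,3,3-trimethyl-7-oxabicyclo[4.1.0]heptane-2-carboxylate F3. i-Bu2AlH in CH2Cl2 at −78 °C should give [(1S,5R,6R)-5-(tert-butyldimethylsilyloxy)-1,3,3-trimethyl-7-oxabicyclo[4.1.0]heptan-2-yl]methanol F4. Dess–Martin periodinane with NaHCO3 should give (1S,5R,6R)-5-(tert-butyldimethylsilyloxy)-1,3,3-trimethyl-7-oxabicyclo[4.1.0]heptane-2-carbaldehyde F5, which is not isolated. Et3N should open it to (3S,4R)-4-(tert-butyldimethylsilyloxy)-3-hydroxy-2,6,6-trimethylcyclohex-1-ene-1-carbaldehyde F6. TBSOTf/2,6-lutidine then gives 11. Steps 4–7 are replaced.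

**Further compounds**
F1 | step 2 | ethyl 4-hydroxy-2,6,6-trimethylcyclohex-2-ene-1-carboxylate (racemic at the carbinol) | CCOC(=O)C1C(C)=CC(O)CC1(C)C
F2 | step 2 | ethyl (4S)-4-acetoxy-2,6,6-trimethylcyclohex-2-ene-1-carboxylate | CCOC(=O)C1C(C)=C[C@@H](OC(C)=O)CC1(C)C
F3 | step 4 | ethyl (1S,5R,6R)-5-(tert-butyldimethylsilyloxy)-1,3,3-trimethyl-7-oxabicyclo[4.1.0]heptane-2-carboxylate | CCOC(=O)C1[C@]2(C)O[C@@H]2[C@H](O[Si](C)(C)C(C)(C)C)CC1(C)C
F4 | step 4 | [(1S,5R,6R)-5-(tert-butyldimethylsilyloxy)-1,3,3-trimethyl-7-oxabicyclo[4.1.0]heptan-2-yl]methanol | OCC1[C@]2(C)O[C@@H]2[C@H](O[Si](C)(C)C(C)(C)C)CC1(C)C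
F5 | step 4 | (1S,5R,6R)-5-(tert-butyldimethylsilyloxy)-1,3,3-trimethyl-7-oxabicyclo[4.1.0]heptane-2-carbaldehyde | O=CC1[C@]2(C)O[C@@H]2[C@H](O[Si](C)(C)C(C)(C)C)CC1(C)C
F6 | step 4 | (3S,4R)-4-(tert-butyldimethylsilyloxy)-3-hydroxy-2,6,6-trimethylcyclohex-1-ene-1-carbaldehyde | O=CC1=C(C)[C@H](O)[C@H](O[Si](C)(C)C(C)(C)C)CC1(C)C
F7 | step 12 | [(3S,4R)-3,4-bis(tert-butyldimethylsilyloxy)-2,6,6-trimethylcyclohex-1-en-1-yl]methyl bromide | BrCC1=C(C)[C@H](O[Si](C)(C)C(C)(C)C)[C@H](O[Si](C)(C)C(C)(C)C)CC1(C)C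
F8 | step 12 | {[(3S,4R)-3,4-bis(tert-butyldimethylsilyloxy)-2,6,6-trimethylcyclohex-1-en-1-yl]methyl}triphenylphosphonium bromide | [Br-].c1ccccc1[P+](c1ccccc1)(c1ccccc1)CC1=C(C)[C@H](O[Si](C)(C)C(C)(C)C)[C@H](O[Si](C)(C)C(C)(C)C)CC1(C)C
F9 | step 12 | {[(3S,4R)-3,4-bis(tert-butyldimethylsilyloxy)-2,6,6-trimethylcyclohex-1-en-1-yl]methylidene}triphenylphosphorane | c1ccccc1P(c1ccccc1)(c1ccccc1)=CC1=C(C)[C@H](O[Si](C)(C)C(C)(C)C)[C@H](O[Si](C)(C)C(C)(C)C)CC1(C)C
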